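**Remarks before the route**

Assumption: both isocitrate residues are taken with the configuration that the SMILES encodes, (R) at the ether carbon C1' and (R) at C2' (ether oxygen and carboxymethyl group syn along the backbone joining the two carboxyl carbons). This is not the threo arrangement of natural isocitric acid, and the route is aimed at the encoded diastereomer.

Numbering: drimane numbering for the decalins (ring A = C1–C5, C10; ring B = C5–C10; C11 = CH2O on C9; C12 = exocyclic methylene carbon on C8; C13 = CH3 on C10; C14 = 4β-CH3; C15 = 4α carbon). Unit A is the gem-dimethyl decalin, unit B the C15-oxygenated one. Isocitrate: C1' (ether carbon, bears CO2Me), C2', C3' (CH2 of the carboxymethyl arm). Acyclic chains are numbered as dodecatrienes (C1 = OCH2, C12 = (E)-terminal carbon); on cyclisation C1→C11, C2→C9, C3→C8, C6→C5, C7→C10, C10→C3, C11→C4, C12→C15, CH2Si carbon→C12.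

## Analysis of the target

The target is a hetero-dimer of two drim-8(12)-ene trans-decalins; each carries at C11 an ether oxygen bound to C1' of an isocitrate, and the C2' carboxyl of isocitrate A is esterified with the C15 hydroxyl of unit B. There are eleven stereocentres: C5, C9, C10 in unit A, C4, C5, C9, C10 in unit B (5α-H, 9α-H, 10β-CH3, C15 equatorial), and (1'R,2'R) in each isocitrate. The terpene and isocitrate parts do not control each other, so each needs its own source of absolute configuration. Six carboxyl groups occur in three states: three methyl esters, one hindered inter-unit ester and two free CH2CO2H groups. The sensitive groups are the exocyclic C8=C12 alkenes (acid moves them into the ring; ozonolysis and hydrogenation are excluded) and the β-alkoxy esters (the C2'–H is acidic; base can expel the terpenyl oxygen by E1cB or epimerise C1' and C2'). The feature the strategy is tied to: the three C–O linkages sit on CH2 groups next to fully substituted ring carbons, C11 on C9 (between C8 and quaternary C10) in both units and C15 on quaternary C4 in ring A of unit B. These are poor SN2 sites in the decalin, but in an acyclic chain the same carbons are C1 and the (E)-terminal C12, both allylic. Unit B is the hard part: C15 is an unactivated equatorial methyl group on a ring with no other function, so no chiral-pool terpenoid offers it.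

## Retrosynthetic reasoning

**C15–O ester (31 ← 29 ← 27 + 23).** The inter-unit ester is cut last in the analysis and made last but one in the synthesis. It is the only linkage that cannot pass through the cyclisation, because an ester on the future C15 would open the neighbouring epoxide by carbonyl participation. The cut gives two halves of equal size; the forward step is acylation of a neopentyl alcohol by a β-alkoxy acid. The two tert-butyl esters of 29 mark the carboxymethyl groups that end as free acids.

**Both halves from one alcohol (27 and 23 ← 22).** Alcohol 22 carries the unit B decalin and an isocitrate whose C2' carboxyl is still an N-acyl oxazolidinone. Methanolysis gives the unit B half 23. Removal of the C15 oxygen (24, 25) and hydroperoxide cleavage give the unit A acid 27. One decalin synthesis thus serves both units, and the imide acts as a latent methyl ester or a latent free acid.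

**C3 oxygen (22 ← 19).** A 3β-hydroxyl is added retrosynthetically; it is the trace of the epoxide that starts the cyclisation. Forward, it is removed by radical deoxygenation, and the C15 silyl ether is cleaved.

**Key disconnection (19 ← 18).** The bonds C4–C5 and C9–C10 are cut, which opens both rings. The precursor 18 is an acyclic triene whose only stereogenic element in the chain is a trisubstituted epoxide; the product has two rings, five new stereocentres and the exocyclic alkene. C11 and C15 revert to allylic carbons, so the ether is already in place before the rings exist.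

**Chain functionalisation (18 ← 14).** The epoxide comes from an allylic alcohol by asymmetric epoxidation, the C12 oxygen from allylic oxidation of the (E)-terminal methyl group, and the allylsilane from cross-coupling of the vinyl iodide. The iodide is a placeholder: it survives etherification and the selenium oxidation, fixes the C2=C3 geometry, and lets silicon enter only after the allylic C1–O bond is an ether and no longer a leaving group.

**C1–O ether (14 ← 13 + 7).** The ether is cut at the primary allylic carbon. Forward, a silver-assisted alkylation of the secondary hydroxyl of 7 forms it without an alkoxide and without touching C1'.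

**C1'–C2' bond (7 ← 4 + 5).** A syn-aldol between the succinate-derived imide 4 and the glyoxylate 5 sets both isocitrate stereocentres from the auxiliary 1. It also delivers the three carboxyl groups in three different forms (methyl ester, tert-butyl ester, imide).

**Iodide 13 ← 8.** The C4–C5 bond and the C1 carbon are cut; forward, a three-carbon homologation of 8 to the alkynol 10 and a hydroalumination–iodination give the (Z)-iodoalkene.

## Alternatives that were turned down

**Alternative 1:** (the textbook route) Disconnection: both C11–O ether bonds and the C15–O ester bond between finished decalins from the chiral pool. Forward: (+)-sclareolide A1 is degraded to albicanol A2, a 15-hydroxy analogue A3 serves for unit B, each C11 hydroxyl displaces the triflate A4 of a (2S,3R)-2-hydroxy triester with inversion, and the halves are esterified. Turned down for three reasons.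
- A3 cannot be reached from A1 or another cheap terpenoid, because ring A carries no group that could direct oxidation to C15; unit B would still need a de novo synthesis.
- The etherification pairs a β-branched, weakly nucleophilic alcohol with a secondary triflate whose neighbouring C2'–H is α to an ester. Elimination to the aconitate is expected to outrun substitution. The reverse polarity is an SN2 at an isobutyl-type carbon between two fully substituted centres in a homoallylic system.
- This weak step would be run twice, late, on the most valuable intermediates.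

**Alternative 2:** Disconnection: the four ring bonds C4–C5 and C9–C10 of both decalins at once. Forward key step: two-fold Lewis-acid bicyclisation of the fully assembled acyclic dimer A5 (both ethers and the inter-unit ester in place, two epoxides, two allylsilanes) to the bis-decalin A6. Turned down because the ester carbonyl on C12 of chain B is placed to open the activated epoxide at C11 through a five-membered acyloxonium ion before the alkene can. In addition, the gem-dimethyl epoxide of chain A has no allylic hydroxyl and needs its own enantioselective sequence, two chains must be built, and two cyclisation yields multiply in one late step.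

**Alternative 3:** Disconnection: the same four ring bonds in the radical mode. Forward key step: two-fold bicyclisation of the all-methyl bis-epoxide A7 with Cp2TiCl (trivalent titanium), which tolerates the pre-formed ester and ends in exocyclic alkenes, to give A6. Turned down because homolytic epoxide opening gives a planar tertiary radical at C11. The epoxide configuration is then not passed on to C4, and methyl and acyloxymethyl differ too little in size, so the one quaternary stereocentre of unit B that cannot be corrected later would form as a mixture. Chain A would again need a separate enantiopure epoxide.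

Key step: step 11

## Route

Step 1
Reactants: 1 (R)-4-benzyloxazolidin-2-one; 2 4-(tert-butoxy)-4-oxobutanoic acid
Product: 4 tert-butyl 4-[(4R)-4-benzyl-2-oxooxazolidin-3-yl]-4-oxobutanoate, via mixed pivalic anhydride 3 (not isolated)
Conditions: t-BuCOCl, Et3N, THF, −20 °C; then 1, LiCl, −20 °C → rt
Reagents that add atoms: none
Why: Mixed-anhydride N-acylation of the oxazolidinone; the tert-butyl ester is inert and no stereocentre is touched.

Step 2
Reactants: 4 tert-butyl 4-[(4R)-4-benzyl-2-oxooxazolidin-3-yl]-4-oxobutanoate; 5 methyl glyoxylate (freshly distilled)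
Product: 7 1-methyl 5-tert-butyl (2R,3R)-3-[(4R)-4-benzyl-2-oxooxazolidine-3-carbonyl]-2-hydroxypentanedioate, via (Z)-dibutylboron enolate 6 (not isolated)
Conditions: Bu2BOTf, i-Pr2NEt, CH2Cl2, −78 → 0 °C; 5, −78 → 0 °C; then pH 7 buffer, MeOH, 30% H2O2, 0 °C
Reagents that add atoms: none
Why: Evans syn-aldol: the (Z)-boron enolate adds through a chair Zimmerman–Traxler transition state on the face away from the benzyl group, which with the (R)-auxiliary should give the (2R,3R) syn adduct. Both isocitrate stereocentres are set here, and the three carboxyl groups emerge as methyl ester, tert-butyl ester and imide.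

Step 3
Reactants: 8 geranyl bromide, (2E)-1-bromo-3,7-dimethylocta-2,6-diene
Product: 10 (6E)-7,11-dimethyldodeca-6,10-dien-2-yn-1-ol, via lithium (5E)-6,10-dimethylundeca-5,9-dien-1-yn-1-ide 9 (not isolated)
Conditions: HC≡CCH2Br, n-BuLi (2 equiv), TMEDA, Et2O/hexane, −78 °C; 8, −78 → −20 °C; then (CH2O)n, → rt; H2O
Reagents that add atoms: propargyl bromide, C#CCBr; formaldehyde (as paraformaldehyde), C=O
Why: The propargylic carbon of 1,3-dilithiopropyne is alkylated by the allylic bromide (SN2, E-alkene kept) and the remaining acetylide is trapped by formaldehyde, a three-carbon homologation in one flask.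

Step 4
Reactants: 10 (6E)-7,11-dimethyldodeca-6,10-dien-2-yn-1-ol
Product: 12 (2Z,6E)-3-iodo-7,11-dimethyldodeca-2,6,10-trien-1-ol, via sodium cyclic alkenylalkoxyaluminate 11 (not isolated)
Conditions: NaAlH2(OCH2CH2OMe)2, THF, 0 °C; then I2, −78 → 0 °C
Reagents that add atoms: iodine, II
Why: Alkoxide-directed trans-hydroalumination places aluminium on C3 in a five-membered alkoxyaluminate, and iodinolysis with retention gives the (Z)-3-iodo allylic alcohol. This alkene geometry later decides the configuration at C9.

Step 5
Reactants: 12 (2Z,6E)-3-iodo-7,11-dimethyldodeca-2,6,10-trien-1-ol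
Product: 13 (2Z,6E)-1-bromo-3-iodo-7,11-dimethyldodeca-2,6,10-triene
Conditions: CBr4, PPh3, CH2Cl2, 0 °C
Reagents that add atoms: tetrabromomethane, BrC(Br)(Br)Br
Why: Appel bromination of a primary allylic alcohol under neutral conditions; substitution at C1 without allylic transposition is expected.

Step 6
Reactants: 13 (2Z,6E)-1-bromo-3-iodo-7,11-dimethyldodeca-2,6,10-triene; 7 1-methyl 5-tert-butyl (2R,3R)-3-[(4R)-4-benzyl-2-oxooxazolidine-3-carbonyl]-2-hydroxypentanedioate
Product: 14 1-methyl 5-tert-butyl (2R,3R)-3-[(4R)-4-benzyl-2-oxooxazolidine-3-carbonyl]-2-[(2Z,6E)-3-iodo-7,11-dimethyldodeca-2,6,10-trienyloxy]pentanedioate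
Conditions: 7 (2.5 equiv, excess recovered), Ag2O, 4 Å MS, CH2Cl2, rt, dark
Reagents that add atoms: none
Why: Purdie-type O-alkylation: the secondary hydroxyl attacks the silver-activated primary allylic bromide. No alkoxide is formed, so retro-aldol, β-elimination and epimerisation of 7 are avoided, and C1' keeps its configuration because its C–O bond is not broken.

Step 7
Reactants: 14 the iodo-trienyl ether from step 6
Product: 15 1-methyl 5-tert-butyl (2R,3R)-3-[(4R)-4-benzyl-2-oxooxazolidine-3-carbonyl]-2-[(2Z,6E,10E)-12-hydroxy-3-iodo-7,11-dimethyldodeca-2,6,10-trienyloxy]pentanedioate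
Conditions: SeO2 (cat.), t-BuOOH, salicylic acid (cat.), CH2Cl2, 0 °C → rt
Reagents that add atoms: tert-butyl hydroperoxide, CC(C)(C)OO
Why: SeO2-catalysed allylic oxidation (ene reaction, then 2,3-sigmatropic shift) should select the (E)-methyl group of the terminal, most electron-rich trisubstituted alkene and give the (E)-allylic alcohol; the iodoalkene is deactivated.

Step 8
Reactants: 15 the 12-hydroxy iodo-trienyl ether from step 7
Product: 16 1-methyl 5-tert-butyl (2R,3R)-3-[(4R)-4-benzyl-2-oxooxazolidine-3-carbonyl]-2-{(2Z,6E,10E)-12-hydroxy-7,11-dimethyl-3-[(trimethylsilyl)methyl]dodeca-2,6,10-trienyloxy}pentanedioate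
Conditions: Me3SiCH2MgCl, ZnCl2, THF, 0 °C; then 15, Pd(PPh3)4 (5 mol%), THF, rt → 40 °C
Reagents that add atoms: (trimethylsilyl)methylmagnesium chloride (transmetalated to zinc), C[Si](C)(C)C[Mg]Cl
Why: Negishi coupling: oxidative addition of the vinyl iodide to zerovalent palladium, transmetalation from the β-hydrogen-free alkylzinc and reductive elimination with retention of the Z geometry; the zinc reagent tolerates esters, imide and the free hydroxyl. Silicon enters only now, because an allylic halide that already carried it would ionise and lose the silyl group.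

Step 9
Reactants: 16 the allylsilane allylic alcohol from step 8
Product: 17 1-methyl 5-tert-butyl (2R,3R)-3-[(4R)-4-benzyl-2-oxooxazolidine-3-carbonyl]-2-{(2Z,6E)-(10S,11S)-10,11-epoxy-12-hydroxy-7,11-dimethyl-3-[(trimethylsilyl)methyl]dodeca-2,6-dienyloxy}pentanedioate
Conditions: Ti(Oi-Pr)4, L-(+)-diethyl tartrate, t-BuOOH, 4 Å MS, CH2Cl2, −20 °C
Reagents that add atoms: tert-butyl hydroperoxide, CC(C)(C)OO
Why: Sharpless asymmetric epoxidation: only the alkene with a free allylic hydroxyl reacts, and the L-(+)-tartrate complex delivers oxygen to the face that gives the (10S,11S)-epoxide. This reagent-controlled epoxide is the source of all decalin stereocentres.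

Step 10
Reactants: 17 the epoxy alcohol from step 9
Product: 18 1-methyl 5-tert-butyl (2R,3R)-3-[(4R)-4-benzyl-2-oxooxazolidine-3-carbonyl]-2-{(2Z,6E)-(10S,11S)-12-(tert-butyldimethylsilyloxy)-10,11-epoxy-7,11-dimethyl-3-[(trimethylsilyl)methyl]dodeca-2,6-dienyloxy}pentanedioate
Conditions: TBSCl, imidazole, DMF, 0 °C → rt
Reagents that add atoms: tert-butyldimethylsilyl chloride, CC(C)(C)[Si](C)(C)Cl
Why: Silylation of the primary hydroxyl; a silyl ether and not an ester is chosen so that no neighbouring group can open the epoxide in step 11.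

Step 11
Reactants: 18 the epoxy allylsilane from step 10
Product: 19 1-methyl 5-tert-butyl (2R,3R)-3-[(4R)-4-benzyl-2-oxooxazolidine-3-carbonyl]-2-{[(3S,4R,5R,9S,10S)-15-(tert-butyldimethylsilyloxy)-3-hydroxydrim-8(12)-en-11-yl]oxy}pentanedioate (3β-OH; 4α-CH2OTBS; 5α-H; 9α-H; 10β-CH3)
Conditions: MeAlCl2 (4 equiv), CH2Cl2, −78 °C, short reaction time; Et3N/MeOH, then aq. NaHCO3
Reagents that add atoms: none
Why: MeAlCl2 activates the epoxide, the C6=C7 alkene attacks the tertiary epoxide carbon C11 from the backside (bond C4–C5), the tertiary cation at C7 is captured by C2 of the allylsilane (bond C9–C10), and loss of silicon from the β-silyl cation at C3 should give the exocyclic C8=C12 alkene only. The closest known reaction type is the Lewis-acid-promoted, epoxide-initiated and allylsilane-terminated cation–olefin polycyclisation. Ring A closes in the 6-endo mode at the more substituted epoxide carbon and ring B in the 6-endo mode on the trisubstituted alkene, both through chair-like folds. C3 keeps the epoxide configuration (equatorial oxygen) and C4 is set by inversion at C11, so the E-disposed CH2OTBS becomes the equatorial C15. C5 and C10 follow from anti addition across the (6E)-alkene (trans fusion), and C9 from the (2Z)-allylsilane geometry, which places CH2O equatorial (9β). The absolute sense of the fold is dictated by the (10S,11S)-epoxide. The step needs opening at C11 and not at C10, which the tertiary centre and the six-membered chair transition state should secure; it also needs the allylic ether to survive, which the low temperature and the weakly basic, ester-flanked ether oxygen should secure. Two rings, five stereocentres and the exocyclic alkene are formed, and the two allylic CH2O carbons of the chain become the hindered C11 and C15 positions.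

Step 12
Reactants: 19 the 3β-hydroxy decalin from step 11
Product: 20 the 3-O-(phenoxythiocarbonyl) derivative of 19
Conditions: PhOC(S)Cl, pyridine, DMAP, CH2Cl2, rt
Reagents that add atoms: O-phenyl chlorothionoformate, S=C(Cl)Oc1ccccc1
Why: Thionoacylation of the equatorial secondary hydroxyl prepares the Barton–McCombie deoxygenation; no other hydroxyl is free.

Step 13
Reactants: 20 the thionocarbonate from step 12
Product: 21 1-methyl 5-tert-butyl (2R,3R)-3-[(4R)-4-benzyl-2-oxooxazolidine-3-carbonyl]-2-{[(4R,5R,9S,10S)-15-(tert-butyldimethylsilyloxy)drim-8(12)-en-11-yl]oxy}pentanedioate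
Conditions: Bu3SnH, AIBN (cat.), toluene, 90 °C
Reagents that add atoms: none
Why: Barton–McCombie deoxygenation: the stannyl radical adds to C=S, β-scission gives the secondary C3 radical, and this abstracts hydrogen from Bu3SnH. The exocyclic alkene is remote and C4 is not touched.

Step 14
Reactants: 21 the silyl ether from step 13
Product: 22 1-methyl 5-tert-butyl (2R,3R)-3-[(4R)-4-benzyl-2-oxooxazolidine-3-carbonyl]-2-{[(4R,5R,9S,10S)-15-hydroxydrim-8(12)-en-11-yl]oxy}pentanedioate
Conditions: HF·pyridine, pyridine, THF, 0 °C → rt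
Reagents that add atoms: none
Why: Buffered fluoride cleavage of the primary silyl ether; the β-alkoxy esters, the tert-butyl ester and the exocyclic alkene should be left intact.

Step 15
Reactants: 22 the 15-hydroxy imide from step 14
Product: 23 1,2-dimethyl 3-tert-butyl (1R,2R)-1-{[(4R,5R,9S,10S)-15-hydroxydrim-8(12)-en-11-yl]oxy}propane-1,2,3-tricarboxylate
Conditions: MeMgBr, MeOH, CH2Cl2, 0 °C
Reagents that add atoms: methanol (as bromomagnesium methoxide), CO
Why: Methanolysis of the N-acyl oxazolidinone by the weakly basic magnesium alkoxide at the exocyclic carbonyl should give the methyl ester without epimerisation at C2' or β-elimination; the auxiliary is released.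

Step 16
Reactants: 22 the 15-hydroxy imide from step 14
Product: 24 the 15-O-(imidazol-1-ylthiocarbonyl) derivative of 22
Conditions: 1,1'-thiocarbonyldiimidazole, DMAP (cat.), ClCH2CH2Cl, 70 °C
Reagents that add atoms: 1,1'-thiocarbonyldiimidazole, S=C(n1ccnc1)n1ccnc1
Why: Acylation of the primary neopentyl hydroxyl gives the radical precursor for removal of the C15 oxygen.

Step 17
Reactants: 24 the thiocarbonylimidazolide from step 16
Product: 25 1-methyl 5-tert-butyl (2R,3R)-3-[(4R)-4-benzyl-2-oxooxazolidine-3-carbonyl]-2-{[(5S,9S,10S)-drim-8(12)-en-11-yl]oxy}pentanedioate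
Conditions: Bu3SnH (slow addition), 1,1'-azobis(cyclohexanecarbonitrile) (cat.), xylene, 140 °C
Reagents that add atoms: none
Why: Barton–McCombie deoxygenation of a primary thiocarbonyl derivative; the higher temperature drives β-scission to the primary radical, which has no β-leaving group and no low-energy rearrangement path. C4 becomes the gem-dimethyl carbon of unit A.

Step 18
Reactants: 25 the albicanyl ether imide from step 17
Product: 27 (2R)-2-[(1R)-1-(albicanyloxy)-2-methoxy-2-oxoethyl]-4-(tert-butoxy)-4-oxobutanoic acid, via peroxy acid 26 (not isolated)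
Conditions: LiOH, 30% H2O2, THF/H2O (3:1), 0 °C; then aq. Na2SO3; 1 M HCl to pH 3
Reagents that add atoms: hydrogen peroxide (as lithium hydroperoxide), OO
Why: The hydroperoxide anion attacks the exocyclic imide carbonyl in preference to the methyl and tert-butyl esters, and sulfite reduces the peroxy acid before acidification, so no peracid meets the alkene.

Step 19
Reactants: 27 the unit A acid from step 18; 23 the unit B alcohol from step 15
Product: 29 di-tert-butyl ester of the target (both CH2CO2H groups as tert-butyl esters), via mixed 2,4,6-trichlorobenzoic anhydride 28 (not isolated)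
Conditions: 2,4,6-Cl3C6H2COCl, Et3N, THF, rt; then 23, DMAP, toluene, rt → 40 °C
Reagents that add atoms: none
Why: Yamaguchi esterification: DMAP opens the mixed anhydride at the aliphatic carbonyl and the acylpyridinium is trapped by the neopentyl primary alcohol. This is the only bond of the dimer made after the cyclisation.

Step 20
Reactants: 29 di-tert-butyl ester of the target
Product: 31 target CNP0139922.3, via bis(trimethylsilyl) ester 30 (not isolated)
Conditions: TMSOTf, 2,6-lutidine, CH2Cl2, 0 °C; then pH 4 aqueous buffer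
Reagents that add atoms: none
Why: Silyl-triflate-mediated cleavage of the tert-butyl esters (alkyl–oxygen scission to isobutene, buffered by lutidine) gives silyl esters that hydrolyse on work-up. The methyl esters, the inter-unit ester, the ethers and the acid-sensitive exocyclic alkenes should be unaffected under the buffered conditions.

## Compound list

1 | (R)-4-benzyloxazolidin-2-one | O=C1N[C@H](Cc2ccccc2)CO1 | starting material
2 | 4-(tert-butoxy)-4-oxobutanoic acid | CC(C)(C)OC(=O)CCC(=O)O | starting material
3 | 4-(tert-butoxy)-4-oxobutanoic pivalic anhydride | CC(C)(C)OC(=O)CCC(=O)OC(=O)C(C)(C)C | intermediate (not isolated)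
4 | tert-butyl 4-[(4R)-4-benzyl-2-oxooxazolidin-3-yl]-4-oxobutanoate | CC(C)(C)OC(=O)CCC(=O)N1[C@H](Cc2ccccc2)COC1=O | intermediate
5 | methyl glyoxylate | COC(=O)C=O | starting material
6 | (Z)-dibutylboron enolate of 4 | CCCCB(CCCC)O/C(=C\CC(=O)OC(C)(C)C)N1[C@H](Cc2ccccc2)COC1=O | intermediate (not isolated)
7 | 1-methyl 5-tert-butyl (2R,3R)-3-[(4R)-4-benzyl-2-oxooxazolidine-3-carbonyl]-2-hydroxypentanedioate | O[C@@H](C(=O)OC)[C@@H](CC(=O)OC(C)(C)C)C(=O)N1[C@H](Cc2ccccc2)COC1=O | intermediate
8 | geranyl bromide | CC(C)=CCC/C(C)=C/CBr | starting material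
9 | lithium (5E)-6,10-dimethylundeca-5,9-dien-1-yn-1-ide | [Li]C#CCC/C=C(\C)CCC=C(C)C | intermediate (not isolated)
10 | (6E)-7,11-dimethyldodeca-6,10-dien-2-yn-1-ol | OCC#CCC/C=C(\C)CCC=C(C)C | intermediate
11 | sodium cyclic alkenyl(alkoxy)bis(2-methoxyethoxy)aluminate of 10 (Al on C3) | [Na+].COCCO[Al-]1(OCCOC)OCC=C1CC/C=C(\C)CCC=C(C)C | intermediate (not isolated)
12 | (2Z,6E)-3-iodo-7,11-dimethyldodeca-2,6,10-trien-1-ol | OC/C=C(\I)CC/C=C(\C)CCC=C(C)C | intermediate
13 | (2Z,6E)-1-bromo-3-iodo-7,11-dimethyldodeca-2,6,10-triene | BrC/C=C(\I)CC/C=C(\C)CCC=C(C)C | intermediate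
14 | 2-O-[(2Z,6E)-3-iodo-7,11-dimethyldodeca-2,6,10-trienyl] ether of 7 | CC(C)=CCC/C(C)=C/CC/C(I)=C/CO[C@@H](C(=O)OC)[C@@H](CC(=O)OC(C)(C)C)C(=O)N1[C@H](Cc2ccccc2)COC1=O | intermediate
15 | (10E)-12-hydroxy derivative of 14 | OC/C(C)=C/CC/C(C)=C/CC/C(I)=C/CO[C@@H](C(=O)OC)[C@@H](CC(=O)OC(C)(C)C)C(=O)N1[C@H](Cc2ccccc2)COC1=O | intermediate
16 | (2Z,6E,10E)-3-[(trimethylsilyl)methyl] analogue of 15 | OC/C(C)=C/CC/C(C)=C/CC/C(C[Si](C)(C)C)=C/CO[C@@H](C(=O)OC)[C@@H](CC(=O)OC(C)(C)C)C(=O)N1[C@H](Cc2ccccc2)COC1=O | intermediate
17 | (10S,11S)-10,11-epoxide of 16 | OC[C@]1(C)O[C@H]1CC/C(C)=C/CC/C(C[Si](C)(C)C)=C/CO[C@@H](C(=O)OC)[C@@H](CC(=O)OC(C)(C)C)C(=O)N1[C@H](Cc2ccccc2)COC1=O | intermediate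
18 | 12-O-tert-butyldimethylsilyl ether of 17 | CC(C)(C)[Si](C)(C)OC[C@]1(C)O[C@H]1CC/C(C)=C/CC/C(C[Si](C)(C)C)=C/CO[C@@H](C(=O)OC)[C@@H](CC(=O)OC(C)(C)C)C(=O)N1[C@H](Cc2ccccc2)COC1=O | intermediate
19 | (3S,4R,5R,9S,10S)-15-(TBS-oxy)-3-hydroxydrim-8(12)-en-11-yl ether of 7 | CC(C)(C)[Si](C)(C)OC[C@]1(C)[C@@H](O)CC[C@]2(C)[C@@H](CO[C@@H](C(=O)OC)[C@@H](CC(=O)OC(C)(C)C)C(=O)N3[C@H](Cc4ccccc4)COC3=O)C(=C)CC[C@@H]12 | intermediate
20 | 3-O-(phenoxythiocarbonyl) derivative of 19 | CC(C)(C)[Si](C)(C)OC[C@]1(C)[C@@H](OC(=S)Oc3ccccc3)CC[C@]2(C)[C@@H](CO[C@@H](C(=O)OC)[C@@H](CC(=O)OC(C)(C)C)C(=O)N3[C@H](Cc4ccccc4)COC3=O)C(=C)CC[C@@H]12 | intermediate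
21 | (4R,5R,9S,10S)-15-(TBS-oxy)drim-8(12)-en-11-yl ether of 7 | CC(C)(C)[Si](C)(C)OC[C@]1(C)CCC[C@]2(C)[C@@H](CO[C@@H](C(=O)OC)[C@@H](CC(=O)OC(C)(C)C)C(=O)N3[C@H](Cc4ccccc4)COC3=O)C(=C)CC[C@@H]12 | intermediate
22 | (4R,5R,9S,10S)-15-hydroxydrim-8(12)-en-11-yl ether of 7 | OC[C@]1(C)CCC[C@]2(C)[C@@H](CO[C@@H](C(=O)OC)[C@@H](CC(=O)OC(C)(C)C)C(=O)N3[C@H](Cc4ccccc4)COC3=O)C(=C)CC[C@@H]12 | intermediate
23 | 1,2-dimethyl 3-tert-butyl (1R,2R)-1-[(15-hydroxydrim-8(12)-en-11-yl)oxy]propane-1,2,3-tricarboxylate (unit B half) | OC[C@]1(C)CCC[C@]2(C)[C@@H](CO[C@@H](C(=O)OC)[C@@H](CC(=O)OC(C)(C)C)C(=O)OC)C(=C)CC[C@@H]12 | intermediate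
24 | 15-O-(imidazol-1-ylthiocarbonyl) derivative of 22 | S=C(OC[C@]1(C)CCC[C@]2(C)[C@@H](CO[C@@H](C(=O)OC)[C@@H](CC(=O)OC(C)(C)C)C(=O)N3[C@H](Cc4ccccc4)COC3=O)C(=C)CC[C@@H]12)n1ccnc1 | intermediate
25 | (5S,9S,10S)-drim-8(12)-en-11-yl (albicanyl) ether of 7 | C=C1CC[C@H]2C(C)(C)CCC[C@]2(C)[C@H]1CO[C@@H](C(=O)OC)[C@@H](CC(=O)OC(C)(C)C)C(=O)N1[C@H](Cc2ccccc2)COC1=O | intermediate
26 | peroxy acid from 25 (C2' carboxyl as CO3H) | C=C1CC[C@H]2C(C)(C)CCC[C@]2(C)[C@H]1CO[C@@H](C(=O)OC)[C@@H](CC(=O)OC(C)(C)C)C(=O)OO | intermediate (not isolated)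
27 | (2R)-2-[(1R)-1-(albicanyloxy)-2-methoxy-2-oxoethyl]-4-(tert-butoxy)-4-oxobutanoic acid (unit A half) | C=C1CC[C@H]2C(C)(C)CCC[C@]2(C)[C@H]1CO[C@@H](C(=O)OC)[C@@H](CC(=O)OC(C)(C)C)C(=O)O | intermediate
28 | mixed anhydride of 27 with 2,4,6-trichlorobenzoic acid | C=C1CC[C@H]2C(C)(C)CCC[C@]2(C)[C@H]1CO[C@@H](C(=O)OC)[C@@H](CC(=O)OC(C)(C)C)C(=O)OC(=O)c1c(Cl)cc(Cl)cc1Cl | intermediate (not isolated)
29 | di-tert-butyl ester of the target | C=C1CC[C@H]2C(C)(C)CCC[C@]2(C)[C@H]1CO[C@@H](C(=O)OC)[C@@H](CC(=O)OC(C)(C)C)C(=O)OC[C@]1(C)CCC[C@]2(C)[C@@H](CO[C@@H](C(=O)OC)[C@@H](CC(=O)OC(C)(C)C)C(=O)OC)C(=C)CC[C@@H]12 | intermediate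
30 | bis(trimethylsilyl) ester of the target | C=C1CC[C@H]2C(C)(C)CCC[C@]2(C)[C@H]1CO[C@@H](C(=O)OC)[C@@H](CC(=O)O[Si](C)(C)C)C(=O)OC[C@]1(C)CCC[C@]2(C)[C@@H](CO[C@@H](C(=O)OC)[C@@H](CC(=O)O[Si](C)(C)C)C(=O)OC)C(=C)CC[C@@H]12 | intermediate (not isolated)
31 | CNP0139922.3: isocitrate A (C1' methyl ester, free C3' acid) as C1'-O-albicanyl ether, its C2' carboxyl esterified with C15-OH of unit B, which carries at C11 the C1'-O-ether of isocitrate B (dimethyl ester, free C3' acid) | C=C1CC[C@H]2C(C)(C)CCC[C@]2(C)[C@H]1CO[C@@H](C(=O)OC)[C@@H](CC(=O)O)C(=O)OC[C@]1(C)CCC[C@]2(C)[C@@H](CO[C@@H](C(=O)OC)[C@@H](CC(=O)O)C(=O)OC)C(=C)CC[C@@H]12 | target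

## Step count and risk

Total step count: 20. Longest linear sequence: 17 steps (from 8 through steps 3–14 and 16–20 to 31).

**Step 11 (key step).** The allylic C1–O ether may ionise under the Lewis acid (the allyl cation would be β-silyl-stabilised), the epoxide may open at C10 or rearrange to a ketone, or the tert-butyl ester may be lost to the aluminium reagent; each diverts material before the second ring closes. Fallback in the radical mode, from 15: a Negishi methylation (MeZnCl, Pd(PPh3)4) would give the (2E,6E,10E)-12-hydroxyfarnesyl ether F1; the same asymmetric epoxidation would give the (10S,11S)-epoxy alcohol F2; silylation would give the silyl ether F3. Cp2TiCl (trivalent titanium, from Cp2TiCl2 and Mn dust, THF, rt) would then open the epoxide homolytically and fold F3 by radical bicyclisation with exocyclic alkene formation. The route is rejoined at 19 after chromatographic removal of the C4 epimer that this non-stereospecific mode is expected to form.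

**Step 6.** Alkylation of the hindered secondary hydroxyl may be slower than consumption of the bromide by adventitious water on the silver surface. Fallback from 12: Cl3CCN and DBU (cat.) would give the allylic trichloroacetimidate F4, which would be coupled with 7 under TMSOTf catalysis (CH2Cl2/cyclohexane, 0 °C) at the stage where no acid-sensitive allylsilane is present; this rejoins the route at 14.

**Step 7.** Over-oxidation to the enal and competing oxidation at the internal allylic positions may lower the yield of the alcohol. Fallback from 14: the oxidation would be driven to the aldehyde stage (stoichiometric SeO2, then Dess–Martin periodinane on the crude mixture) to give the (10E)-12-oxo enal F5, which would be reduced 1,2 under Luche conditions (NaBH4, CeCl3, MeOH, −78 °C) to 15.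

**Step 17.** Fragmentation to a primary radical is slow, so reduction of the thiocarbonyl group without C–O cleavage (return of the alcohol) may compete. Fallback from 22: Dess–Martin oxidation would give the non-enolisable C15 aldehyde F6, tosylhydrazide would give the tosylhydrazone F7, and reduction with catecholborane followed by NaOAc and warming would give the methyl group and rejoin the route at 25.

**Step 19.** Acylation of the neopentyl alcohol may be slow enough for the activated acid to epimerise at C2' or lose the albicanyloxy group by β-elimination. Fallback with reversed polarity, from 23: Tf2O and 2,6-di-tert-butylpyridine would give the neopentyl triflate F8 (no β-hydrogen, so no elimination); acid 27, deprotonated in the flask with Cs2CO3 in DMF, would displace it as the carboxylate without any activation of the acid, rejoining the route at 29.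

## Further compounds

F1 | step 11 | (2E,6E,10E)-12-hydroxy-3,7,11-trimethyldodeca-2,6,10-trienyl ether of 7 | OC/C(C)=C/CC/C(C)=C/CC/C(C)=C/CO[C@@H](C(=O)OC)[C@@H](CC(=O)OC(C)(C)C)C(=O)N1[C@H](Cc2ccccc2)COC1=O
F2 | step 11 | (10S,11S)-10,11-epoxide of F1 | OC[C@]1(C)O[C@H]1CC/C(C)=C/CC/C(C)=C/CO[C@@H](C(=O)OC)[C@@H](CC(=O)OC(C)(C)C)C(=O)N1[C@H](Cc2ccccc2)COC1=O
F3 | step 11 | 12-O-tert-butyldimethylsilyl ether of F2 | CC(C)(C)[Si](C)(C)OC[C@]1(C)O[C@H]1CC/C(C)=C/CC/C(C)=C/CO[C@@H](C(=O)OC)[C@@H](CC(=O)OC(C)(C)C)C(=O)N1[C@H](Cc2ccccc2)COC1=O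
F4 | step 6 | (2Z,6E)-3-iodo-7,11-dimethyldodeca-2,6,10-trienyl 2,2,2-trichloroacetimidate | N=C(OC/C=C(\I)CC/C=C(\C)CCC=C(C)C)C(Cl)(Cl)Cl
F5 | step 7 | (10E)-12-oxo derivative (enal) of 14 | O=C/C(C)=C/CC/C(C)=C/CC/C(I)=C/CO[C@@H](C(=O)OC)[C@@H](CC(=O)OC(C)(C)C)C(=O)N1[C@H](Cc2ccccc2)COC1=O
F6 | step 17 | C15 aldehyde from 22 | O=C[C@]1(C)CCC[C@]2(C)[C@@H](CO[C@@H](C(=O)OC)[C@@H](CC(=O)OC(C)(C)C)C(=O)N3[C@H](Cc4ccccc4)COC3=O)C(=C)CC[C@@H]12
F7 | step 17 | tosylhydrazone of F6 | Cc1ccc(cc1)S(=O)(=O)N/N=C/[C@]1(C)CCC[C@]2(C)[C@@H](CO[C@@H](C(=O)OC)[C@@H](CC(=O)OC(C)(C)C)C(=O)N3[C@H](Cc4ccccc4)COC3=O)C(=C)CC[C@@H]12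
F8 | step 19 | C15 triflate of 23 | FC(F)(F)S(=O)(=O)OC[C@]1(C)CCC[C@]2(C)[C@@H](CO[C@@H](C(=O)OC)[C@@H](CC(=O)OC(C)(C)C)C(=O)OC)C(=C)CC[C@@H]12
A1 | alternative 1 | (+)-sclareolide | CC1(C)CCC[C@]2(C)[C@H]3CC(=O)O[C@]3(C)CC[C@@H]12
A2 | alternative 1 | albicanol | C=C1CC[C@H]2C(C)(C)CCC[C@]2(C)[C@H]1CO
A3 | alternative 1 | 15-hydroxyalbicanol | OC[C@]1(C)CCC[C@]2(C)[C@@H](CO)C(=C)CC[C@@H]12
A4 | alternative 1 | 1,2-dimethyl 3-tert-butyl (1S,2R)-1-(trifluoromethylsulfonyloxy)propane-1,2,3-tricarboxylate | FC(F)(F)S(=O)(=O)O[C@H](C(=O)OC)[C@@H](CC(=O)OC(C)(C)C)C(=O)OC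
A5 | alternative 2 | acyclic bis(epoxy allylsilane) dimer with both ethers and the inter-unit ester in place | CC1(C)O[C@H]1CC/C(C)=C/CC/C(C[Si](C)(C)C)=C/CO[C@@H](C(=O)OC)[C@@H](CC(=O)OC(C)(C)C)C(=O)OC[C@]1(C)O[C@H]1CC/C(C)=C/CC/C(C[Si](C)(C)C)=C/CO[C@@H](C(=O)OC)[C@@H](CC(=O)OC(C)(C)C)C(=O)OC
A6 | alternative 2 | 3β,3'β-dihydroxy derivative of 29 | C=C1CC[C@H]2C(C)(C)[C@@H](O)CC[C@]2(C)[C@H]1CO[C@@H](C(=O)OC)[C@@H](CC(=O)OC(C)(C)C)C(=O)OC[C@]1(C)[C@@H](O)CC[C@]2(C)[C@@H](CO[C@@H](C(=O)OC)[C@@H](CC(=O)OC(C)(C)C)C(=O)OC)C(=C)CC[C@@H]12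
A7 | alternative 3 | acyclic all-methyl bis(epoxyfarnesyl) dimer | CC1(C)O[C@H]1CC/C(C)=C/CC/C(C)=C/CO[C@@H](C(=O)OC)[C@@H](CC(=O)OC(C)(C)C)C(=O)OC[C@]1(C)O[C@H]1CC/C(C)=C/CC/C(C)=C/CO[C@@H](C(=O)OC)[C@@H](CC(=O)OC(C)(C)C)C(=O)OC
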